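Readings and results come from a simulation with constants of no real substance; the scatter is artificial.

Begin at early times in the blue run: at 0.333 h it holds 7.7 % of left-handed product and 1.5 % of right-handed product, so the single-handed catalyst serves the left-handed substrate faster.

in all of them: left-handed substrate 20 mM; right-handed substrate 20 mM

|  | reagent | catalyst | remark | time |
|---|---|---|---|---|
| blue | 24 mM | 2.4 mM | run made earlier |  |
| green | 24 mM | 12 mM | run made earlier |  |
| winter | 24.0 mM | 2.0 mM |  | 8.0 h |
| midnight | 24.0 mM | 4.0 mM |  | 8.0 h |
| noon | 24.0 mM | 8.0 mM |  | 8.0 h |

| run | time / h | left-handed product / % | right-handed substrate / % | right-handed product / % | left-handed substrate / % |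
|---|---|---|---|---|---|
| blue | 0.333 | 7.7 | 49.0 | 1.5 | 42.3 |
| blue | 0.500 | 10.0 | 47.8 | 1.8 | 40.3 |
| blue | 0.667 | 12.0 | 47.7 | 2.4 | 38.3 |
| blue | 1.00 | 14.9 | 46.8 | 2.9 | 34.9 |
| blue | 1.50 | 17.5 | 46.5 | 3.6 | 32.4 |
| blue | 2.50 | 20.1 | 45.7 | 4.5 | 29.4 |
| blue | 4.00 | 22.0 | 45.1 | 5.2 | 27.4 |
| green | 0.500 | 27.7 | 43.1 | 6.6 | 22.0 |
| green | 1.00 | 33.4 | 41.2 | 8.6 | 17.1 |
| green | 1.50 | 34.8 | 40.4 | 9.3 | 15.1 |
| green | 2.50 | 36.2 | 40.0 | 9.9 | 13.8 |
| green | 3.00 | 36.3 | 39.8 | 10.4 | 14.2 |
| green | 4.00 | 37.3 | 39.6 | 10.1 | 12.8 |

(standard deviation of a reading: 0.3 percentage points)

- catalyst is single-handed; left-handed substrate and right-handed substrate are mirror images of each other, charged as a racemate, each of them at the stated concentration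
- candidate steps: reagent + catalyst + left-handed substrate -> catalyst + left-handed product; reagent + catalyst + right-handed substrate -> catalyst + right-handed product; 2 reagent -> homo dimer

* which of these there is most of at the end, counted by the substrate in it, winter (right-handed substrate / left-handed substrate / right-handed product / left-handed product)
* which of these there is most of at the end, counted by the substrate in it, midnight (right-handed substrate / left-handed substrate / right-handed product / left-handed product)
* which of these there is most of at the end, counted by the substrate in it, noon (right-handed substrate / left-handed substrate / right-handed product / left-handed product)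
* final amount of the leader among these, as a percentage of the left-handed substrate and right-handed substrate together charged, in winter
* final amount of the leader among these, as a percentage of the left-handed substrate and right-handed substrate together charged, in midnight
* final amount of the leader among these, as a percentage of the left-handed substrate and right-handed substrate together charged, in noon

Carry one number from these runs: the selectivity factor, the natural log of the fraction left of the left-handed substrate's own charge divided by the same log for the right-handed substrate. Blue's last reading gives 5.83. Green's gives 5.84, with 12 mM of catalyst against 2.4 mM. So take the log of the left-handed fraction, divide by the factor, and undo the log: that is the right-handed fraction.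

Now build the flask. Take the main step first: reagent stands at 1.20 equivalents to the left-handed substrate, so this step can consume that substrate and leave the right-handed substrate whole. Add the right-handed step, and the two substrates share the reagent. A left-handed fraction of 0.100 then means a right-handed fraction of 67.4 %, and the two together need 1.23 equivalents, a little over the charge.

Add the dimer step last. At their last readings blue's products hold 45.3 % of its reagent and green's 79.0 %, so green's larger catalyst charge has put more of the reagent into product. Call the log of one over the left-handed fraction the depth. Give blue one more gain like its last, for a final depth of 0.672. Take green's as 1.36. Draw a straight line through these two on the log of the catalyst, and run it past blue for winter, which has less catalyst. My depths are 0.594 for winter, 0.891 for midnight and 1.19 for noon. The factor turns these into right-handed substrate at 45.2 %, 42.9 % and 40.8 %. In noon, left-handed product reaches about 34.8 %, so right-handed substrate leads there.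

The forecast, saying “the catalyst favours the left-handed substrate”, names right-handed substrate in each flask at 45 %, 43 % and 40.8 %.

The flasks give right-handed substrate as leader in each, at 45.2 % in winter, 43.1 % in midnight and 40.9 % in noon.

    reagent + catalyst + left-handed substrate → catalyst + left-handed product (k = 3.30 M⁻² s⁻¹)
    reagent + catalyst + right-handed substrate → catalyst + right-handed product (k = 0.570 M⁻² s⁻¹)
    2 reagent → homo dimer (k = 0.00810 M⁻¹ s⁻¹)

At 0.463 h in midnight, the left-handed substrate has a half-life by its own step of 1.4 h against 8.3 h for the right-handed substrate by its step, a ratio of 5.79, and midnight ends with 42 % of the left-handed charge, for which the factor gives 86.2 % of the right-handed charge against 86 % found. The neighbour of midnight charged with 96 mM of reagent ends with 5.57 % of left-handed substrate, for which the factor gives 34.3 % of right-handed substrate, and that flask holds 34.2 %.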